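**Retrosynthetic overview**
1. The last operations are O-demethylation (BBr3) and, before it, OH-directed ortho/para dibromination of ring B. Ring A with its bromine pattern is bought as 3,5-dibromosalicylaldehyde (CHO → OH by Baeyer–Villiger), so ring B is the only ring formed.
2. Ring B arene ⇐ oxidative aromatisation of a 3-bromo-6-aryloxycyclohex-2-enone. Its vinylic Br becomes the central bromine (meta to OH, para to the ether O), which no phenol-directed bromination can place.
3. Bromoenone ⇐ 4-aryloxy-4-(tert-butoxycarbonyl)cyclohexane-1,3-dione, by deoxybromination at the unhindered carbonyl and then loss of the tert-butyl ester as isobutene and CO2.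
4. Dione ⇐ intramolecular Claisen closure of a keto diester. That diester comes from the key step, the intermolecular Michael addition of an aryloxymalonate to methyl vinyl ketone (C5–C6 bond of ring B).
5. Aryloxymalonate ⇐ 3,5-dibromo-2-methoxyphenol + tert-butyl bromoacetate (C–O bond of the ether bridge) + methyl chloroformate (C-acylation).

Assumption: the target has no stereocentre and no configurationally stable axis, so it is achiral and no enantiocontrol is needed. Compounds 8 and 10–16 are handled as racemates, and their stereocentre is erased in step 9.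

**Route**

Step 1
Reactants: 1 3,5-dibromo-2-hydroxybenzaldehyde
Product: 2 3,5-dibromo-2-methoxybenzaldehyde
Conditions: MeI (1.5 equiv), K2CO3, DMF, rt
Reagents that add atoms: iodomethane, CI
Why: Williamson-type SN2 O-methylation of the acidic phenoxide masks the oxygen that must end as the free ring-A hydroxyl, and no stereocentre is involved.

Step 2
Reactants: 2 3,5-dibromo-2-methoxybenzaldehyde
Product: 4 3,5-dibromo-2-methoxyphenol, via aryl formate 3 (not isolated)
Conditions: mCPBA (1.5 equiv), CH2Cl2, reflux; then cat. K2CO3, MeOH, rt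
Reagents that add atoms: mCPBA (3-chloroperoxybenzoic acid), OOC(=O)c1cccc(Cl)c1
Why: Baeyer–Villiger oxidation, in which the ortho-methoxy-substituted aryl group migrates from the Criegee adduct in preference to hydride, followed by base-catalysed methanolysis of the labile aryl formate, converts CHO into the OH that will carry the ether bridge and leaves both bromines ortho and para to the masked hydroxyl as the target requires.

Step 3
Reactants: 4 3,5-dibromo-2-methoxyphenol; 5 tert-butyl bromoacetate
Product: 6 tert-butyl 2-(3,5-dibromo-2-methoxyphenoxy)acetate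
Conditions: K2CO3, acetone, reflux
Reagents that add atoms: none
Why: Williamson ether synthesis: SN2 attack of the phenoxide on a primary, carbonyl-activated bromide makes the C–O bond of the future diaryl ether under conditions that touch neither the aryl bromides nor the tert-butyl ester.

Step 4
Reactants: 6 tert-butyl 2-(3,5-dibromo-2-methoxyphenoxy)acetate; 7 methyl chloroformate
Product: 8 1-tert-butyl 3-methyl 2-(3,5-dibromo-2-methoxyphenoxy)propanedioate (racemic)
Conditions: LiHMDS (2.2 equiv), THF, −78 °C; 7 (1.2 equiv), −78 → −20 °C; cold 1 M HCl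
Reagents that add atoms: none
Why: Crossed Claisen-type C-acylation of the lithium ester enolate by the chloroformate, with the second equivalent of base deprotonating the more acidic malonate as it forms so that acylation stops cleanly; the new stereocentre is racemic, labile and of no consequence.

Step 5
Reactants: 8 1-tert-butyl 3-methyl 2-(3,5-dibromo-2-methoxyphenoxy)propanedioate; 9 but-3-en-2-one (methyl vinyl ketone)
Product: 10 1-tert-butyl 3-methyl 2-(3,5-dibromo-2-methoxyphenoxy)-2-(3-oxobutyl)propanedioate (racemic)
Conditions: 9 (1.3 equiv), DBU (10 mol %), MeCN, 0 °C → rt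
Reagents that add atoms: none
Why: Base-catalysed intermolecular Michael addition of the soft, doubly stabilised aryloxymalonate anion to the unhindered enone gives only the 1,4-adduct and forges the C5–C6 bond of the future ring B; the quaternary stereocentre is formed as a racemate and is erased in step 9.

Step 6
Reactants: 10 1-tert-butyl 3-methyl 2-(3,5-dibromo-2-methoxyphenoxy)-2-(3-oxobutyl)propanedioate
Product: 11 tert-butyl 1-(3,5-dibromo-2-methoxyphenoxy)-2,4-dioxocyclohexane-1-carboxylate (racemic)
Conditions: KOtBu (1.5 equiv), THF, 0 °C → rt; cold 1 M HCl to pH 3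
Reagents that add atoms: none
Why: Intramolecular Claisen (Dieckmann-type) condensation of the dimedone-synthesis kind: the methyl-ketone enolate closes a six-membered ring on the methyl ester rather than on the bulky tert-butyl ester, and irreversible deprotonation of the acidic 1,3-dione pulls the equilibria, retro-Michael included, to the product.

Step 7
Reactants: 11 tert-butyl 1-(3,5-dibromo-2-methoxyphenoxy)-2,4-dioxocyclohexane-1-carboxylate
Product: 13 tert-butyl 4-bromo-1-(3,5-dibromo-2-methoxyphenoxy)-2-oxocyclohex-3-ene-1-carboxylate (racemic), via enol oxyphosphonium bromide 12 (not isolated)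
Conditions: Ph3PBr2 (1.15 equiv, commercial), Et3N (1.2 equiv), CH2Cl2, 0 °C → rt
Reagents that add atoms: dibromotriphenylphosphorane, Br[P+](c1ccccc1)(c1ccccc1)c1ccccc1.[Br-]
Why: Deoxybromination of a vinylogous acid by Appel-type oxyphosphonium activation: the enolate binds phosphorus through the oxygen remote from the quaternary carbon and bromide then replaces Ph3PO by conjugate addition–elimination, which puts bromine on the carbon that becomes para to the ether oxygen.

Step 8
Reactants: 13 tert-butyl 4-bromo-1-(3,5-dibromo-2-methoxyphenoxy)-2-oxocyclohex-3-ene-1-carboxylate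
Product: 15 3-bromo-6-(3,5-dibromo-2-methoxyphenoxy)cyclohex-2-en-1-one (racemic), via beta-keto acid 14 (not isolated)
Conditions: TFA/CH2Cl2 (1:2), rt; concentrate; toluene, 80 °C
Reagents that add atoms: none
Why: Acidolysis (E1) of the tert-butyl ester frees a beta-keto acid that decarboxylates through the usual six-membered cyclic transition state, and the alpha'-enol formed ketonises without disturbing the water-sensitive vinylogous acyl bromide because no aqueous base or nucleophile is present.

Step 9
Reactants: 15 3-bromo-6-(3,5-dibromo-2-methoxyphenoxy)cyclohex-2-en-1-one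
Product: 18 5-bromo-2-(3,5-dibromo-2-methoxyphenoxy)phenol, via alpha'-bromo ketone 16 (not isolated), via cross-conjugated dienone 17 (not isolated)
Conditions: CuBr2 (2.2 equiv), LiBr (1.1 equiv), dry MeCN, reflux
Reagents that add atoms: none
Why: Oxidative aromatisation by alpha'-bromination and dehydrobromination: CuBr2 brominates the aryloxy-substituted enol carbon, the labile bromo ketone loses HBr to the cross-conjugated dienone, and dienone–phenol tautomerisation gives the arene with loss of the only stereocentre, ring A being too deactivated to compete.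

Step 10
Reactants: 18 5-bromo-2-(3,5-dibromo-2-methoxyphenoxy)phenol
Product: 20 2,3,4-tribromo-6-(3,5-dibromo-2-methoxyphenoxy)phenol, via para-monobrominated phenol 19 (not isolated)
Conditions: Br2 (2.1 equiv), AcOH, rt → 40 °C; aq NaHSO3 wash
Reagents that add atoms: bromine, BrBr
Why: Electrophilic aromatic bromination governed by the free hydroxyl, whose only open para and ortho positions flank the bromine already present, while the position ortho to the ether oxygen is meta to OH and ring A is a deactivated dibromoanisole with its activated positions blocked.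

Step 11
Reactants: 20 2,3,4-tribromo-6-(3,5-dibromo-2-methoxyphenoxy)phenol
Product: 22 2,3,4-tribromo-6-(3,5-dibromo-2-hydroxyphenoxy)phenol (target), via bis(dibromoboryl) ether 21 (not isolated)
Conditions: BBr3 (3 equiv), CH2Cl2, −78 °C → rt; then ice/H2O
Reagents that add atoms: none
Why: Lewis-acid ether cleavage: BBr3 complexes the twisted di-ortho-substituted methoxy oxygen and bromide removes the methyl group by SN2, the diaryl ether and all C–Br bonds being inert, and water hydrolyses the aryl borates to the achiral target.

**Compound list**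
1 | 3,5-dibromo-2-hydroxybenzaldehyde (3,5-dibromosalicylaldehyde) | O=Cc1cc(Br)cc(Br)c1O | starting material
2 | 3,5-dibromo-2-methoxybenzaldehyde | COc1c(Br)cc(Br)cc1C=O | intermediate
3 | 3,5-dibromo-2-methoxyphenyl formate (not isolated) | COc1c(Br)cc(Br)cc1OC=O | intermediate
4 | 3,5-dibromo-2-methoxyphenol | COc1c(Br)cc(Br)cc1O | intermediate
5 | tert-butyl bromoacetate | CC(C)(C)OC(=O)CBr | starting material
6 | tert-butyl 2-(3,5-dibromo-2-methoxyphenoxy)acetate | COc1c(Br)cc(Br)cc1OCC(=O)OC(C)(C)C | intermediate
7 | methyl chloroformate | COC(=O)Cl | starting material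
8 | 1-tert-butyl 3-methyl 2-(3,5-dibromo-2-methoxyphenoxy)propanedioate (racemic) | COC(=O)C(Oc1cc(Br)cc(Br)c1OC)C(=O)OC(C)(C)C | intermediate
9 | but-3-en-2-one (methyl vinyl ketone) | CC(=O)C=C | starting material
10 | 1-tert-butyl 3-methyl 2-(3,5-dibromo-2-methoxyphenoxy)-2-(3-oxobutyl)propanedioate (racemic) | COC(=O)C(CCC(C)=O)(Oc1cc(Br)cc(Br)c1OC)C(=O)OC(C)(C)C | intermediate
11 | tert-butyl 1-(3,5-dibromo-2-methoxyphenoxy)-2,4-dioxocyclohexane-1-carboxylate (racemic) | CC(C)(C)OC(=O)C1(Oc2cc(Br)cc(Br)c2OC)CCC(=O)CC1=O | intermediate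
12 | {[4-(tert-butoxycarbonyl)-4-(3,5-dibromo-2-methoxyphenoxy)-3-oxocyclohex-1-en-1-yl]oxy}(triphenyl)phosphonium bromide (racemic, not isolated) | CC(C)(C)OC(=O)C1(Oc2cc(Br)cc(Br)c2OC)CCC(O[P+](c2ccccc2)(c2ccccc2)c2ccccc2)=CC1=O.[Br-] | intermediate
13 | tert-butyl 4-bromo-1-(3,5-dibromo-2-methoxyphenoxy)-2-oxocyclohex-3-ene-1-carboxylate (racemic) | CC(C)(C)OC(=O)C1(Oc2cc(Br)cc(Br)c2OC)CCC(Br)=CC1=O | intermediate
14 | 4-bromo-1-(3,5-dibromo-2-methoxyphenoxy)-2-oxocyclohex-3-ene-1-carboxylic acid (racemic, not isolated) | OC(=O)C1(Oc2cc(Br)cc(Br)c2OC)CCC(Br)=CC1=O | intermediate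
15 | 3-bromo-6-(3,5-dibromo-2-methoxyphenoxy)cyclohex-2-en-1-one (racemic) | COc1c(Br)cc(Br)cc1OC1CCC(Br)=CC1=O | intermediate
16 | 3,6-dibromo-6-(3,5-dibromo-2-methoxyphenoxy)cyclohex-2-en-1-one (racemic, not isolated) | COc1c(Br)cc(Br)cc1OC1(Br)CCC(Br)=CC1=O | intermediate
17 | 5-bromo-2-(3,5-dibromo-2-methoxyphenoxy)cyclohexa-2,5-dien-1-one (not isolated) | COc1c(Br)cc(Br)cc1OC1=CCC(Br)=CC1=O | intermediate
18 | 5-bromo-2-(3,5-dibromo-2-methoxyphenoxy)phenol | COc1c(Br)cc(Br)cc1Oc1ccc(Br)cc1O | intermediate
19 | 4,5-dibromo-2-(3,5-dibromo-2-methoxyphenoxy)phenol (not isolated) | COc1c(Br)cc(Br)cc1Oc1cc(Br)c(Br)cc1O | intermediate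
20 | 2,3,4-tribromo-6-(3,5-dibromo-2-methoxyphenoxy)phenol | COc1c(Br)cc(Br)cc1Oc1cc(Br)c(Br)c(Br)c1O | intermediate
21 | dibromo{2,3,4-tribromo-6-[3,5-dibromo-2-(dibromoboranyloxy)phenoxy]phenoxy}borane (not isolated) | BrB(Br)Oc1c(Br)cc(Br)cc1Oc1cc(Br)c(Br)c(Br)c1OB(Br)Br | intermediate
22 | 2,3,4-tribromo-6-(3,5-dibromo-2-hydroxyphenoxy)phenol (achiral) | Oc1c(Br)cc(Br)cc1Oc1cc(Br)c(Br)c(Br)c1O | target

**Totals**
Total step count: 11. Longest linear sequence: 11 steps (1 → 22, fully linear).

**Three steps most likely to fail (in route order)**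

Risk 1 (step 6, ring closure). The dangers are retro-Michael loss of 9 under strong base, ester exchange by tert-butoxide, and slow attack next to the quaternary carbon.
- The fallback leaves the malonate series. It sets out from 4 and comes back at 15, bypassing steps 3–8.
- O-alkylation of 4 with chloroacetone (K2CO3, cat. KI, acetone, reflux) gives 1-(3,5-dibromo-2-methoxyphenoxy)propan-2-one F1.
- KOtBu (2 equiv) in THF at 0 °C with slow addition of methyl acrylate brings about Michael addition through the more stabilised aryloxy-substituted enolate. This gives methyl 4-(3,5-dibromo-2-methoxyphenoxy)-5-oxohexanoate F2.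
- F2 closes in the same pot, by Claisen condensation of its methyl ketone on the ester, to 4-(3,5-dibromo-2-methoxyphenoxy)cyclohexane-1,3-dione F3.
- Ph3PBr2/Et3N in CH2Cl2 then acts through {[4-(3,5-dibromo-2-methoxyphenoxy)-3-oxocyclohex-1-en-1-yl]oxy}(triphenyl)phosphonium bromide F4 and delivers 15.
- Regiocontrol of the bromination now rests only on the steric and inductive bias of the secondary aryloxy carbon, so 15 has to be purified by chromatography.

Risk 2 (step 7, deoxybromination). The dangers are attack of the phosphorus reagent or adventitious HBr on the tert-butyl ester, and a sluggish reaction of the hindered dione.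
- The fallback separates activation from halide delivery. It sets out from 11 and comes back at 13.
- Tf2O with 2,6-lutidine (CH2Cl2, −78 °C) sulfonylates the unhindered enol oxygen. The product is tert-butyl 1-(3,5-dibromo-2-methoxyphenoxy)-2-oxo-4-(trifluoromethanesulfonyloxy)cyclohex-3-ene-1-carboxylate F5.
- F5 is an isolable vinylogous acyl triflate, so its regiochemistry can be checked by NMR.
- LiBr (3 equiv, THF, rt) then replaces triflate by conjugate addition–elimination under neutral conditions to give 13.

Risk 3 (step 9, aromatisation). The dangers are incomplete oxidation, HBr-induced cleavage of the alpha-aryloxy ketone, and hydrolysis of the bromoenone by traces of water. Partial further bromination of 18 to 19 is harmless because 19 lies on the route.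
- The fallback replaces halogenation/dehydrohalogenation by a selenoxide elimination. It sets out from 15 and comes back at 18 through 17.
- LiHMDS (THF, −78 °C) forms the kinetic cross-conjugated alpha'-enolate. PhSeBr traps it as 3-bromo-6-(3,5-dibromo-2-methoxyphenoxy)-6-(phenylselanyl)cyclohex-2-en-1-one F6.
- H2O2 with pyridine in CH2Cl2 at 0 °C oxidises F6 to 3-bromo-6-(3,5-dibromo-2-methoxyphenoxy)-6-(phenylseleninyl)cyclohex-2-en-1-one F7.
- F7 undergoes syn elimination towards C5–H below room temperature to give 17, which tautomerises to 18.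

**Further compounds**
F1 | step 6 | 1-(3,5-dibromo-2-methoxyphenoxy)propan-2-one | CC(=O)COc1cc(Br)cc(Br)c1OC
F2 | step 6 | methyl 4-(3,5-dibromo-2-methoxyphenoxy)-5-oxohexanoate (racemic) | COC(=O)CCC(Oc1cc(Br)cc(Br)c1OC)C(C)=O
F3 | step 6 | 4-(3,5-dibromo-2-methoxyphenoxy)cyclohexane-1,3-dione (racemic) | COc1c(Br)cc(Br)cc1OC1CCC(=O)CC1=O
F4 | step 6 | {[4-(3,5-dibromo-2-methoxyphenoxy)-3-oxocyclohex-1-en-1-yl]oxy}(triphenyl)phosphonium bromide (racemic) | COc1c(Br)cc(Br)cc1OC1CCC(O[P+](c2ccccc2)(c2ccccc2)c2ccccc2)=CC1=O.[Br-]
F5 | step 7 | tert-butyl 1-(3,5-dibromo-2-methoxyphenoxy)-2-oxo-4-(trifluoromethanesulfonyloxy)cyclohex-3-ene-1-carboxylate (racemic) | CC(C)(C)OC(=O)C1(Oc2cc(Br)cc(Br)c2OC)CCC(OS(=O)(=O)C(F)(F)F)=CC1=O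
F6 | step 9 | 3-bromo-6-(3,5-dibromo-2-methoxyphenoxy)-6-(phenylselanyl)cyclohex-2-en-1-one (racemic) | COc1c(Br)cc(Br)cc1OC1([Se]c2ccccc2)CCC(Br)=CC1=O
F7 | step 9 | 3-bromo-6-(3,5-dibromo-2-methoxyphenoxy)-6-(phenylseleninyl)cyclohex-2-en-1-one | COc1c(Br)cc(Br)cc1OC1([Se](=O)c2ccccc2)CCC(Br)=CC1=O
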